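**Retrosynthetic overview**
1. Target 13 comes from hexa-O-benzyl ether 12 by one global hydrogenolysis.
2. Key disconnection: the C8(flavan)–CH2 bond of the diarylmethane. Aryl bromide 3 is joined to the aldehyde carbon of 10, used as a benzyl-carbanion equivalent through its N–H hydrazone 11 (Ni-catalysed, loss of N2).
3. Bromide 3 comes from (+)-catechin 1 by benzylation and C8 bromination; both flavan stereocentres are bought.
4. Aldehyde 10 comes from 2-methylphloroglucinol 4: formylation, CHO-directed para-O-methylation, Friedel–Crafts acylation with (R)-2-methylbutanoic acid 7, benzylation.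
5. No ring is formed: the chroman and both benzene rings arrive intact in 1 and 4.

Assumptions: (R)-2-methylbutanoic acid is bought as the single enantiomer. Hydrazone formation and the nickel coupling are run in one pot and counted as one step, as are acid chloride formation and acylation.

**Step 1**
Reactants: 1 (+)-catechin
Product: 2 5,7,3',4'-tetra-O-benzyl-(+)-catechin
Conditions: BnBr (4.4 equiv), K2CO3, DMF, 0 °C → rt, Ar
Reagents that add atoms: benzyl bromide, BrCc1ccccc1
Why: Williamson etherification; carbonate deprotonates only the four phenols, so the aliphatic 3-OH stays free and neither stereocentre is touched.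

**Step 2**
Reactants: 2 5,7,3',4'-tetra-O-benzyl-(+)-catechin
Product: 3 8-bromo-5,7,3',4'-tetra-O-benzyl-(+)-catechin
Conditions: NBS (1.0 equiv), CH2Cl2, −78 °C → rt
Reagents that add atoms: N-bromosuccinimide, O=C1CCC(=O)N1Br
Why: Electrophilic aromatic bromination; the 5,7-dibenzyloxy A ring is the most electron-rich ring and reacts at C8, the established site for protected flavan-3-ols, with no stereocentre involved.

**Step 3**
Reactants: 4 2-methylphloroglucinol
Product: 5 2,4,6-trihydroxy-3-methylbenzaldehyde
Conditions: POCl3 (1.1 equiv), DMF (1.2 equiv), EtOAc, 0 °C → rt; then H2O, 60 °C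
Reagents that add atoms: N,N-dimethylformamide, CN(C)C=O; water, O
Why: Vilsmeier–Haack formylation; the two free ring positions are equivalent and the iminium salt deactivates the ring against a second formylation.

**Step 4**
Reactants: 5 2,4,6-trihydroxy-3-methylbenzaldehyde
Product: 6 2,6-dihydroxy-4-methoxy-3-methylbenzaldehyde
Conditions: Me2SO4 (1.0 equiv), K2CO3 (1.0 equiv), acetone, rt
Reagents that add atoms: dimethyl sulfate, COS(=O)(=O)OC
Why: Williamson O-methylation; the 4-OH para to the formyl group is the most acidic and the only one that cannot hydrogen-bond to the carbonyl, so one equivalent methylates it preferentially, as with phloroacetophenone.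

**Step 5**
Reactants: 6 2,6-dihydroxy-4-methoxy-3-methylbenzaldehyde; 7 (R)-2-methylbutanoic acid
Product: 9 2,6-dihydroxy-4-methoxy-3-methyl-5-[(2R)-2-methylbutanoyl]benzaldehyde, via (2R)-2-methylbutanoyl chloride 8 (not isolated)
Conditions: 7, (COCl)2, cat. DMF, CH2Cl2, 0 °C → rt; then 6, TiCl4 (2.5 equiv), CH2Cl2, 0 °C → rt
Reagents that add atoms: none
Why: Friedel–Crafts C-acylation at the only free ring carbon, which is ortho/para to three oxygen donors; the acid chloride is made without base and TiCl4 is mild towards the methyl ether, so the (R) centre is carried over from 7.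

**Step 6**
Reactants: 9 2,6-dihydroxy-4-methoxy-3-methyl-5-[(2R)-2-methylbutanoyl]benzaldehyde
Product: 10 2,6-bis(benzyloxy)-4-methoxy-3-methyl-5-[(2R)-2-methylbutanoyl]benzaldehyde
Conditions: BnBr (2.4 equiv), K2CO3 (3 equiv), DMF, rt → 40 °C
Reagents that add atoms: benzyl bromide, BrCc1ccccc1
Why: Williamson benzylation in a dipolar aprotic solvent favours O- over C-alkylation, and carbonate is too weak to enolise the twisted, di-ortho-substituted aryl ketone, so the (R) centre is retained.

**Step 7**
Reactants: 10 2,6-bis(benzyloxy)-4-methoxy-3-methyl-5-[(2R)-2-methylbutanoyl]benzaldehyde; 3 8-bromo-5,7,3',4'-tetra-O-benzyl-(+)-catechin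
Product: 12 hexa-O-benzyl ether of the target, via N–H hydrazone 11 (not isolated)
Conditions: 10 (1.3 equiv), N2H4·H2O (1.2 equiv per 10), THF, rt, 1 h; then 3, Ni(cod)2 (10 mol%), PMe3 (40 mol%), DBU, K3PO4, 4 Å MS, THF, 60 °C
Reagents that add atoms: none
Why: Proposed new method: the N–H hydrazone 11 makes the aldehyde carbon a benzyl-carbanion equivalent, so that after oxidative addition of the C8–Br bond of 3 to Ni(0)/PMe3, base-assisted N-coordination, 1,3-shift to the C-bound diazenyl complex, loss of N2 and reductive elimination, two carbons that are both electrophilic in their parent forms are joined with the C8 regiochemistry fixed by the bromide; the closest known reaction type is the Ni/PMe3-catalysed denitrogenative (Wolff–Kishner-type) cross-coupling of aldehyde N–H hydrazones with aryl halides, extended here to two di-ortho-substituted, electron-rich partners, and no stereocentre is formed or touched.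

**Step 8**
Reactants: 12 hexa-O-benzyl ether of the target
Product: 13 target compound CNP0299940.2
Conditions: H2 (1 atm), 20% Pd(OH)2/C, THF/MeOH 1:1, rt; work-up under Ar
Reagents that add atoms: none
Why: Catalytic hydrogenolysis cleaves the six benzyl ethers, while the chelated hindered aryl ketone, the diarylmethane C–C bonds and the flavan C2–O bond survive at 1 atm, so all three stereocentres are untouched.

**Compound list**
1 | (+)-catechin, (2R,3S)-2-(3,4-dihydroxyphenyl)chromane-3,5,7-triol | Oc1cc(O)c2c(c1)O[C@H](c1ccc(O)c(O)c1)[C@@H](O)C2 | starting material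
2 | 5,7,3',4'-tetra-O-benzyl-(+)-catechin, (2R,3S)-5,7-bis(benzyloxy)-2-[3,4-bis(benzyloxy)phenyl]chroman-3-ol | c1ccccc1COc1cc(OCc3ccccc3)c2c(c1)O[C@H](c1ccc(OCc3ccccc3)c(OCc3ccccc3)c1)[C@@H](O)C2 | intermediate
3 | 8-bromo-5,7,3',4'-tetra-O-benzyl-(+)-catechin, (2R,3S)-5,7-bis(benzyloxy)-2-[3,4-bis(benzyloxy)phenyl]-8-bromochroman-3-ol | c1ccccc1COc1cc(OCc3ccccc3)c2c(c1Br)O[C@H](c1ccc(OCc3ccccc3)c(OCc3ccccc3)c1)[C@@H](O)C2 | intermediate
4 | 2-methylphloroglucinol (2-methylbenzene-1,3,5-triol) | Cc1c(O)cc(O)cc1O | starting material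
5 | 2,4,6-trihydroxy-3-methylbenzaldehyde | O=Cc1c(O)cc(O)c(C)c1O | intermediate
6 | 2,6-dihydroxy-4-methoxy-3-methylbenzaldehyde | O=Cc1c(O)cc(OC)c(C)c1O | intermediate
7 | (R)-2-methylbutanoic acid | CC[C@@H](C)C(=O)O | starting material
8 | (2R)-2-methylbutanoyl chloride (not isolated) | CC[C@@H](C)C(=O)Cl | intermediate
9 | 2,6-dihydroxy-4-methoxy-3-methyl-5-[(2R)-2-methylbutanoyl]benzaldehyde | CC[C@@H](C)C(=O)c1c(O)c(C=O)c(O)c(C)c1OC | intermediate
10 | 2,6-bis(benzyloxy)-4-methoxy-3-methyl-5-[(2R)-2-methylbutanoyl]benzaldehyde | CC[C@@H](C)C(=O)c1c(OCc2ccccc2)c(C=O)c(OCc2ccccc2)c(C)c1OC | intermediate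
11 | (E)-N–H hydrazone of 10, (2R)-1-[2,4-bis(benzyloxy)-3-(hydrazinylidenemethyl)-6-methoxy-5-methylphenyl]-2-methylbutan-1-one (not isolated) | CC[C@@H](C)C(=O)c1c(OCc2ccccc2)c(/C=N/N)c(OCc2ccccc2)c(C)c1OC | intermediate
12 | hexa-O-benzyl ether of the target, (2R)-1-[2,4-bis(benzyloxy)-3-{[(2R,3S)-5,7-bis(benzyloxy)-2-[3,4-bis(benzyloxy)phenyl]-3-hydroxychroman-8-yl]methyl}-6-methoxy-5-methylphenyl]-2-methylbutan-1-one | CC[C@@H](C)C(=O)c1c(OCc2ccccc2)c(Cc2c(OCc4ccccc4)cc(OCc4ccccc4)c3c2O[C@H](c2ccc(OCc4ccccc4)c(OCc4ccccc4)c2)[C@@H](O)C3)c(OCc2ccccc2)c(C)c1OC | intermediate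
13 | CNP0299940.2, (2R)-1-[3-{[(2R,3S)-2-(3,4-dihydroxyphenyl)-3,5,7-trihydroxychroman-8-yl]methyl}-2,4-dihydroxy-6-methoxy-5-methylphenyl]-2-methylbutan-1-one | CC[C@@H](C)C(=O)c1c(O)c(Cc2c(O)cc(O)c3c2O[C@H](c2ccc(O)c(O)c2)[C@@H](O)C3)c(O)c(C)c1OC | target

**Step count and risks**
Total steps: 8. Longest linear sequence: 6 steps (4 → 5 → 6 → 9 → 10 → 12 → 13; steps 3–8). The catechin branch (steps 1–2) joins at step 7.

The three steps most likely to fail:

Step 7 (key coupling). Both partners are di-ortho-substituted and the bromide is very electron-rich, so oxidative addition may be slow. Competing paths are Wolff–Kishner reduction of 11 to the methylarene, azine formation, protodebromination of 3, and base-induced erosion of the (R) centre. The enantiomeric purity of 12 should be checked by chiral HPLC. The fallback sets out from 3 and 10. Bromide 3 is treated with n-BuLi (2.1 equiv, THF, −78 °C; the first equivalent forms the C3 alkoxide, the second performs Br/Li exchange) and transmetalated with MgBr2·OEt2 to limit enolisation of the ketone. Addition to the aldehyde of 10 gives the diaryl carbinol F1 as a mixture of carbinol epimers. Ionic hydrogenation of this doubly activated benzhydrol (Et3SiH, TFA, CH2Cl2, −40 °C) gives 12, where the route is rejoined.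

Step 5 (acylation). The formyl group deactivates the ring, the Lewis acid may cleave the methyl ether ortho to the new ketone, and the α-centre may partly racemise. The fallback sets out from 6 and 7. The less hindered 2-OH of 6 is esterified with 7 (EDC, cat. DMAP, CH2Cl2, 0 °C) to give the aryl ester F2. A photo-Fries rearrangement (254 nm, degassed MeCN) moves the acyl group within the solvent cage to the only free ring carbon, which is ortho to the ester oxygen, without any Lewis acid. This comes back to the route at 9.

Step 4 (mono-methylation). The 6-OH can compete with the 4-OH, which is flanked by the ring methyl group, and over-methylation is possible. The fallback sets out from 5. Exhaustive methylation (MeI excess, K2CO3, DMF) gives 2,4,6-trimethoxy-3-methylbenzaldehyde F3. Chelation-directed double demethylation (AlCl3 excess, chlorobenzene, 60–80 °C) then removes only the two methoxy groups ortho to the formyl group and leaves the para one. This comes back to the route at 6.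

**Further compounds**
F1 | step 7 | (2R)-1-[2,4-bis(benzyloxy)-3-{[(2R,3S)-5,7-bis(benzyloxy)-2-[3,4-bis(benzyloxy)phenyl]-3-hydroxychroman-8-yl](hydroxy)methyl}-6-methoxy-5-methylphenyl]-2-methylbutan-1-one (carbinol epimers) | CC[C@@H](C)C(=O)c1c(OCc2ccccc2)c(C(O)c2c(OCc4ccccc4)cc(OCc4ccccc4)c3c2O[C@H](c2ccc(OCc4ccccc4)c(OCc4ccccc4)c2)[C@@H](O)C3)c(OCc2ccccc2)c(C)c1OC
F2 | step 5 | 2-formyl-3-hydroxy-5-methoxy-4-methylphenyl (2R)-2-methylbutanoate | CC[C@@H](C)C(=O)Oc1cc(OC)c(C)c(O)c1C=O
F3 | step 4 | 2,4,6-trimethoxy-3-methylbenzaldehyde | O=Cc1c(OC)cc(OC)c(C)c1OC
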